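**Strategy.** α-Onocerin is cut at its two angular methyl groups: removing C19 and C19′ from C10/C10′ of rings A/B reduces each half to a 6-methoxytetralin and the skeleton to a flat, C2-symmetric dimer tied through C11–C11′. The key step returns both carbons at once. An 8β-hydroxyl on ring B steers a zinc carbenoid onto the β face of each tetrasubstituted C5=C10 ring-fusion alkene, closing two cyclopropanes (C5–C19–C10) that are later opened to 10β-methyl enones. The feature exploited is the fusion alkene shared by rings A and B, with O8 homoallylic to C10. The precursor is a bis(Δ5(10)-octalin) diol with C3 stored as a dioxolane, an 8β-OH and a 9α tether.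

Key step: step 7

Remark on numbering: each half is numbered as a decalin, ring A = C1–C5/C10, ring B = C5–C10; C3 is the carbinol, C4 the gem-dimethyl carbon, C19 the methyl carbon on C10, C26 the methylene carbon on C8, C11 the tether carbon on C9; primes mark the twin; α/β as in steroid drawings with C19 β.

Assumption: the antipode of IpcBH2 is chosen by analogy with its established sense on 1-alkylcycloalkenes (S carbinol carbon from the (+)-α-pinene-derived reagent); if the sense on 6 is opposite, the antipodal reagent is used with no other change.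

**Step 1**
Reactants: 1 6-methoxy-1-tetralone (2 equiv); 2 acetylene
Product: 4 1,1'-(ethyne-1,2-diyl)bis(6-methoxy-1,2,3,4-tetrahydronaphthalen-1-ol), via ethynediylbis(magnesium bromide) 3 (not isolated)
Conditions: EtMgBr (2 equiv per acetylene), THF/toluene, 50 °C; then 1, reflux; NH4Cl (aq)
Reagents that add atoms: acetylene 2, C#C
Why: Double 1,2-addition of the acetylene bis-Grignard (Iotsich reagent) to the aryl ketone should give the symmetrical butynediol, and the two carbinol centres need no control because both are erased in step 3.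

**Step 2**
Reactants: 4 alkynediol
Product: 5 1,1'-(ethane-1,2-diyl)bis(6-methoxy-1,2,3,4-tetrahydronaphthalen-1-ol)
Conditions: H2 (1 atm), PtO2, EtOAc, rt
Reagents that add atoms: none
Why: Catalytic hydrogenation saturates the alkyne to the CH2CH2 tether, and platinum under neutral conditions should leave the tertiary benzylic C–O bonds and the anisole rings untouched.

**Step 3**
Reactants: 5 saturated diol
Product: 6 1,2-bis(6-methoxy-3,4-dihydronaphthalen-1-yl)ethane
Conditions: p-TsOH·H2O (cat.), toluene, 80 °C
Reagents that add atoms: none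
Why: Acid-catalysed E1 dehydration of the tertiary benzylic alcohols under equilibrating conditions should settle on the endocyclic, aryl-conjugated C8=C9 alkene at both ends.

**Step 4**
Reactants: 6 bis(dihydronaphthalene)
Product: 8 (1S,1'S,2S,2'S)-1,1'-(ethane-1,2-diyl)bis(6-methoxy-1,2,3,4-tetrahydronaphthalen-2-ol), via bis(isopinocampheylboryl) adduct 7 (not isolated)
Conditions: IpcBH2 from (+)-α-pinene (2.5 equiv), THF, −25 °C; then NaOH (aq), H2O2, 0 °C → rt
Reagents that add atoms: hydrogen peroxide, OO
Why: Brown asymmetric hydroboration–oxidation adds H to benzylic C9 and B to C8 syn on the reagent-selected β face and oxidises C–B with retention, which sets 8S (8β-OH) and 9S (tether α, trans) in both halves, and because the two ends react independently most of the facial error should end up in a separable meso diol.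

**Step 5**
Reactants: 8 bis(tetralol)
Product: 9 (1S,1'S,2S,2'S)-1,1'-(ethane-1,2-diyl)bis(6-methoxy-1,2,3,4,5,8-hexahydronaphthalen-2-ol)
Conditions: Li, NH3 (l), THF, t-BuOH, −33 °C; then MeOH, NH4Cl
Reagents that add atoms: none
Why: Birch reduction of each anisole ring should give the 1-methoxy-1,4-cyclohexadiene that keeps the tetrasubstituted C5=C10 alkene and the C2=C3 enol ether, while the C8 lithium alkoxides and the C8/C9 stereocentres are inert.

**Step 6**
Reactants: 9 bis(dienol ether) diol; 10 ethylene glycol
Product: 11 bis(Δ5(10)-octalin) diol bis(dioxolane) (each half: 3,3-ethylenedioxy, C5=C10, 8β-OH (8S), 9α tether (9S))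
Conditions: HOCH2CH2OH (excess), p-TsOH·H2O (cat.), THF, 0 °C → rt; Et3N quench
Reagents that add atoms: ethylene glycol 10, OCCO
Why: Acid-catalysed enol ether-to-ketal exchange (protonation at C2, capture of the C3 oxocarbenium ion by the diol) is faster than alkene migration, so C3 is masked as the dioxolane and the Δ5(10) alkene stays in place.

**Step 7**
Reactants: 11 bis(Δ5(10)-octalin) diol bis(dioxolane); 12 diiodomethane
Product: 13 bis(5β,10β-methano) diol bis(dioxolane) (each half: C19 bridging C5 and C10 on the β face, 8β-OH, 9α tether, 3,3-ethylenedioxy)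
Conditions: Et2Zn (6 equiv), CH2I2 (10 equiv), CH2Cl2, −10 °C → rt; NH4Cl (aq)
Reagents that add atoms: diiodomethane 12, ICI
Why: Et2Zn first turns each 8β-hydroxyl into an ethylzinc alkoxide, iodine–zinc exchange with CH2I2 then builds an iodomethylzinc carbenoid on or beside that oxygen, and the CH2 unit is handed to the C5=C10 alkene beneath it through a concerted butterfly transition state. The closest known reaction type is the hydroxyl-directed Simmons–Smith (Furukawa) cyclopropanation of Birch-derived steroidal 5(10)-enes that carry a homoallylic carbinol. Each three-membered ring (C5–C19–C10) closes by a stereospecific syn [2+1] cheletropic addition that forms C5–C19 and C10–C19 in one event. The new centres C5 and C10 and their twins are fixed by the zinc-bound O8, because A(1,2) strain against C1 holds the C9 tether pseudoaxial on the α face and thereby places the trans 8β-oxygen axial over the β face of the alkene. The step needs β-facial selectivity and complete reaction at two hindered alkenes; the first is secured twice over (oxygen delivery on β, tether shielding on α), the second by excess carbenoid, and chemoselectivity follows from the enol ethers of 9 having been stored as dioxolanes in step 6.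

**Step 8**
Reactants: 13 bis(5β,10β-methano) diol bis(dioxolane)
Product: 14 bis(8-O-benzyl ether) of 13
Conditions: NaH, BnBr, n-Bu4NI (cat.), THF/DMF, 0 °C → rt
Reagents that add atoms: benzyl bromide, BrCc1ccccc1
Why: Williamson etherification caps both 8β-hydroxyls with a group that should survive the strong acid, base and hydride of steps 9–11 and that keeps O8 from taking part in the acid step.

**Step 9**
Reactants: 14 bis(benzyl ether)
Product: 16 bis(10β-methyl-4-en-3-one) (each half: C4=C5 enone, 10β-CH3, 8β-OBn, 9α tether), via bis(cyclopropyl ketone) 15 (not isolated)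
Conditions: HCl (3 M, aq), MeOH/THF, 60 °C
Reagents that add atoms: water, O
Why: Ketal hydrolysis is followed by acid-catalysed homoconjugate opening of the β-cyclopropyl ketone, in which the C3 enol pushes electrons through C4 into C5 as C19 is protonated, so only C5–C19 breaks, C10 keeps C19 as its β-methyl group and the Δ4-3-ketone results.

**Step 10**
Reactants: 16 bis(enone)
Product: 17 bis(4,4,10β-trimethyl-5-en-3-one) (each half: C5=C6, 3-ketone, 8β-OBn, 9α tether)
Conditions: KOtBu (5 equiv), MeI (10 equiv), t-BuOH/THF, rt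
Reagents that add atoms: iodomethane, CI
Why: Deconjugative double α-alkylation through the extended dienolate (the classical gem-dimethylation of 4-en-3-ones) should install both C4 methyl groups and move the alkene to C5=C6 without creating a stereocentre.

**Step 11**
Reactants: 17 bis(4,4-dimethyl-5-en-3-one)
Product: 18 bis(3β-ol) (each half: 3β-OH, 4,4-dimethyl, C5=C6, 8β-OBn, 9α tether)
Conditions: NaBH4, MeOH/THF, 0 °C
Reagents that add atoms: none
Why: Hydride reduction of the 4,4-dimethyl-3-ketone should proceed by axial attack on the α face, away from the axial 4β-methyl group, and give the equatorial 3β-alcohol (3S).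

**Step 12**
Reactants: 18 bis(3β-ol)
Product: 19 bis(3β-acetate) of 18
Conditions: Ac2O, pyridine, DMAP (cat.), rt
Reagents that add atoms: acetic anhydride, CC(=O)OC(C)=O
Why: DMAP-catalysed acylation masks the only free hydroxyls (C3) so that C8 can later be oxidised alone.

**Step 13**
Reactants: 19 bis(3β-acetate) bis(benzyl ether)
Product: 21 bis(5α-decalin) 8β-ol 3β-acetate (each half: 5α-H, trans-fused, 3β-OAc, 8β-OH, 9α tether), via debenzylated 5-ene diol diacetate 20 (not isolated)
Conditions: H2 (1 atm), Pd(OH)2/C, EtOAc/AcOH, rt; then PtO2 added, H2 (4 atm), 50 °C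
Reagents that add atoms: none
Why: Hydrogenolysis of the benzyl ethers over palladium is followed by platinum-catalysed syn hydrogenation of the hindered C5=C6 alkene from the α face, because the β face is closed by the axial C19 and 4β-methyl groups, which sets 5α-H and the trans ring fusion.

**Step 14**
Reactants: 21 bis(8β-ol) diacetate
Product: 22 bis(8-ketone) diacetate (each half: 8-oxo, 9α tether, 5α-H, 3β-OAc)
Conditions: Dess–Martin periodinane, NaHCO3, CH2Cl2, rt
Reagents that add atoms: none
Why: Dess–Martin oxidation converts the axial 8β-alcohols into ketones under near-neutral conditions that should leave the acetates and the centres at C5 and C9 alone.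

**Step 15**
Reactants: 22 bis(8-ketone) diacetate
Product: 23 3β,3'β-dihydroxy-8,8'-diketone with natural C9 (each half: 8-oxo, 9β tether/9α-H, 5α-H, 3β-OH)
Conditions: NaOMe, MeOH, 50 °C
Reagents that add atoms: none
Why: Base-mediated enolisation toward C9 equilibrates the axial 9α tether to the equatorial 9β position (relieving its syn-axial contacts with H1α, H5α and H7α) while Zemplén transesterification removes both acetates in the same pot.

**Step 16**
Reactants: 23 dihydroxy diketone
Product: 24 α-onocerin
Conditions: Ph3PCH3Br, KOtBu (excess), toluene, 90 °C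
Reagents that add atoms: methyltriphenylphosphonium bromide, C[P+](c1ccccc1)(c1ccccc1)c1ccccc1.[Br-]
Why: Wittig methylenation of both 8-ketones with excess ylide (the C3 alkoxides are spectators) should install the two exocyclic methylenes, and since C9 already holds its thermodynamically preferred configuration the basic medium cannot erode it.

**Compound list**

1 | 6-methoxy-1-tetralone | COc1ccc2c(c1)CCCC2=O | starting material
2 | acetylene | C#C | starting material
3 | ethynediylbis(magnesium bromide) | Br[Mg]C#C[Mg]Br | intermediate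
4 | 1,1'-(ethyne-1,2-diyl)bis(6-methoxy-1,2,3,4-tetrahydronaphthalen-1-ol), mixture of meso and racemic forms | C(#CC1(O)CCCc2cc(OC)ccc12)C1(O)CCCc2cc(OC)ccc12 | intermediate
5 | 1,1'-(ethane-1,2-diyl)bis(6-methoxy-1,2,3,4-tetrahydronaphthalen-1-ol), diastereomer mixture | C(CC1(O)CCCc2cc(OC)ccc12)C1(O)CCCc2cc(OC)ccc12 | intermediate
6 | 1,2-bis(6-methoxy-3,4-dihydronaphthalen-1-yl)ethane | C(CC1=CCCc2cc(OC)ccc12)C1=CCCc2cc(OC)ccc12 | intermediate
7 | bis(isopinocampheylboryl) adduct of 6 (each C8 bears BH(Ipc) on the β face, each C9 bears H on the β face) | C(C[C@@H]1[C@@H]([BH][C@@H]3C[C@@H]4C[C@H]([C@H]3C)C4(C)C)CCc2cc(OC)ccc12)[C@@H]1[C@@H]([BH][C@@H]3C[C@@H]4C[C@H]([C@H]3C)C4(C)C)CCc2cc(OC)ccc12 | intermediate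
8 | (1S,1'S,2S,2'S)-1,1'-(ethane-1,2-diyl)bis(6-methoxy-1,2,3,4-tetrahydronaphthalen-2-ol) (8β-OH, 9α tether in each half) | C(C[C@@H]1[C@@H](O)CCc2cc(OC)ccc12)[C@@H]1[C@@H](O)CCc2cc(OC)ccc12 | intermediate
9 | (1S,1'S,2S,2'S)-1,1'-(ethane-1,2-diyl)bis(6-methoxy-1,2,3,4,5,8-hexahydronaphthalen-2-ol) | C(C[C@@H]1[C@@H](O)CCC2=C1CC=C(OC)C2)[C@@H]1[C@@H](O)CCC2=C1CC=C(OC)C2 | intermediate
10 | ethylene glycol | OCCO | starting material
11 | bis(Δ5(10)-octalin) diol bis(dioxolane): each half 3,3-ethylenedioxy, C5=C10, (8S)-8β-OH, (9S)-9α tether | C(C[C@@H]1[C@@H](O)CCC2=C1CCC1(C2)OCCO1)[C@@H]1[C@@H](O)CCC2=C1CCC1(C2)OCCO1 | intermediate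
12 | diiodomethane | ICI | starting material
13 | bis(5β,10β-methano) diol bis(dioxolane): each half C19 bridging C5/C10 on the β face, 8β-OH, 9α tether, 3,3-ethylenedioxy | C(C[C@@H]1[C@@H](O)CC[C@@]23C[C@@]12CCC1(C3)OCCO1)[C@@H]1[C@@H](O)CC[C@@]23C[C@@]12CCC1(C3)OCCO1 | intermediate
14 | bis(8-O-benzyl ether) of 13 | C(C[C@@H]1[C@@H](OCc4ccccc4)CC[C@@]23C[C@@]12CCC1(C3)OCCO1)[C@@H]1[C@@H](OCc4ccccc4)CC[C@@]23C[C@@]12CCC1(C3)OCCO1 | intermediate
15 | bis(5β,10β-methano-3-ketone) bis(benzyl ether) | C(C[C@@H]1[C@@H](OCc4ccccc4)CC[C@@]23C[C@@]12CCC(=O)C3)[C@@H]1[C@@H](OCc4ccccc4)CC[C@@]23C[C@@]12CCC(=O)C3 | intermediate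
16 | bis(10β-methyl-4-en-3-one): each half 8β-OBn, 9α tether | C(C[C@@H]1[C@@H](OCc4ccccc4)CCC2=CC(=O)CC[C@]12C)[C@@H]1[C@@H](OCc4ccccc4)CCC2=CC(=O)CC[C@]12C | intermediate
17 | bis(4,4,10β-trimethyl-5-en-3-one): each half 8β-OBn, 9α tether | C(C[C@@H]1[C@@H](OCc4ccccc4)CC=C2C(C)(C)C(=O)CC[C@]12C)[C@@H]1[C@@H](OCc4ccccc4)CC=C2C(C)(C)C(=O)CC[C@]12C | intermediate
18 | bis(3β-ol): each half 3β-OH, 4,4,10β-trimethyl, C5=C6, 8β-OBn, 9α tether | C(C[C@@H]1[C@@H](OCc4ccccc4)CC=C2C(C)(C)[C@@H](O)CC[C@]12C)[C@@H]1[C@@H](OCc4ccccc4)CC=C2C(C)(C)[C@@H](O)CC[C@]12C | intermediate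
19 | bis(3β-acetate) of 18 | C(C[C@@H]1[C@@H](OCc4ccccc4)CC=C2C(C)(C)[C@@H](OC(C)=O)CC[C@]12C)[C@@H]1[C@@H](OCc4ccccc4)CC=C2C(C)(C)[C@@H](OC(C)=O)CC[C@]12C | intermediate
20 | debenzylated 5-ene diol diacetate: each half 3β-OAc, C5=C6, 8β-OH, 9α tether | C(C[C@@H]1[C@@H](O)CC=C2C(C)(C)[C@@H](OC(C)=O)CC[C@]12C)[C@@H]1[C@@H](O)CC=C2C(C)(C)[C@@H](OC(C)=O)CC[C@]12C | intermediate
21 | bis(5α-decalin) diol diacetate: each half 5α-H, 3β-OAc, 8β-OH, 9α tether | C(C[C@@H]1[C@@H](O)CC[C@H]2C(C)(C)[C@@H](OC(C)=O)CC[C@]12C)[C@@H]1[C@@H](O)CC[C@H]2C(C)(C)[C@@H](OC(C)=O)CC[C@]12C | intermediate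
22 | bis(8-ketone) diacetate: each half 8-oxo, 9α tether, 5α-H, 3β-OAc | C(C[C@@H]1C(=O)CC[C@H]2C(C)(C)[C@@H](OC(C)=O)CC[C@]12C)[C@@H]1C(=O)CC[C@H]2C(C)(C)[C@@H](OC(C)=O)CC[C@]12C | intermediate
23 | 3β,3'β-dihydroxy-8,8'-diketone with natural C9 (26,27-dinor-α-onocerin diketone): each half 8-oxo, 9α-H, 5α-H, 3β-OH | C(C[C@H]1C(=O)CC[C@H]2C(C)(C)[C@@H](O)CC[C@]12C)[C@H]1C(=O)CC[C@H]2C(C)(C)[C@@H](O)CC[C@]12C | intermediate
24 | α-onocerin | C=C1CC[C@H]2C(C)(C)[C@@H](O)CC[C@]2(C)[C@H]1CC[C@H]1C(=C)CC[C@H]2C(C)(C)[C@@H](O)CC[C@]12C | target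

**Step count.** Total steps: 16. Longest linear sequence: 16 (1 → 24).

**Steps most likely to fail, with fallbacks**

Step 7. Methylene transfer to two hindered tetrasubstituted alkenes may stall after one ring, lose facial control, or be accompanied by Lewis-acid opening of the dioxolanes. The fallback replaces oxygen-directed zinc carbenoid delivery by sterically controlled dihalocarbene addition and reduction. Setting out from 11, the hydroxyls are benzylated first (NaH, BnBr) to give the bis(benzyl ether) of the diene ketal F1. Dibromocarbene (CHBr3, KOtBu, pentane, 0 °C) is then added; the pseudoaxial 9α tether should screen the α face, giving the bis(5β,10β-dibromomethano) adduct F2. Radical reduction with n-Bu3SnH/AIBN in toluene at 80 °C removes the four bromine atoms and returns to the route at 14.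

Step 13. Hydrogenation of the crowded C5=C6 alkene may stall or lose facial selectivity because the 9α tether leans over the α face. The fallback sets C5 by thermodynamic protonation after C9 has been corrected, not by face-selective hydrogen delivery. The reaction is stopped after the palladium stage and 20 is isolated. Dess–Martin oxidation gives the 5-ene 8-ketone diacetate F3. NaOMe in MeOH then epimerises C9, removes the acetates and moves the β,γ-alkene into conjugation through the extended enolate, whose γ-protonation at C5 should settle on the trans-fused 5α-H 6-en-8-one diol F4. Hydrogenation of the unhindered disubstituted enone alkene (H2, Pd/C, EtOAc), which creates no stereocentre, rejoins the route at 23.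

Step 4. Enantiofacial control by the chiral borane may be insufficient on this substrate, or the first-formed dialkylborane may hydroborate the second alkene intramolecularly. The fallback is a classical resolution. Setting out from 6, hydroboration with BH3·SMe2 and oxidation (NaOH, H2O2) gives the trans,trans-diols as a mixture of racemate and meso form F5. Esterification with (S)-O-methylmandelic acid (DCC, DMAP) and chromatographic separation of the diastereomeric diesters gives the bis[(S)-O-methylmandelate] of the (S,S,S,S)-diol F6. Methanolysis (K2CO3, MeOH) returns to the route at 8.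

**Further compounds**

F1 | step 7 | bis(8-O-benzyl ether) of 11 | C(C[C@@H]1[C@@H](OCc4ccccc4)CCC2=C1CCC1(C2)OCCO1)[C@@H]1[C@@H](OCc4ccccc4)CCC2=C1CCC1(C2)OCCO1
F2 | step 7 | bis(5β,10β-dibromomethano) bis(benzyl ether) bis(dioxolane) | C(C[C@@H]1[C@@H](OCc4ccccc4)CC[C@@]23C(Br)(Br)[C@@]12CCC1(C3)OCCO1)[C@@H]1[C@@H](OCc4ccccc4)CC[C@@]23C(Br)(Br)[C@@]12CCC1(C3)OCCO1
F3 | step 13 | 5-ene 8-ketone diacetate (each half 3β-OAc, C5=C6, 8-oxo, 9α tether) | C(C[C@@H]1C(=O)CC=C2C(C)(C)[C@@H](OC(C)=O)CC[C@]12C)[C@@H]1C(=O)CC=C2C(C)(C)[C@@H](OC(C)=O)CC[C@]12C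
F4 | step 13 | 6-en-8-one diol (each half 3β-OH, 5α-H, C6=C7, 8-oxo, 9α-H) | C(C[C@H]1C(=O)C=C[C@H]2C(C)(C)[C@@H](O)CC[C@]12C)[C@H]1C(=O)C=C[C@H]2C(C)(C)[C@@H](O)CC[C@]12C
F5 | step 4 | trans,trans-1,1'-(ethane-1,2-diyl)bis(6-methoxy-1,2,3,4-tetrahydronaphthalen-2-ol), mixture of racemate and meso form | C(CC1C(O)CCc2cc(OC)ccc12)C1C(O)CCc2cc(OC)ccc12
F6 | step 4 | bis[(S)-O-methylmandelate] of 8 | C(C[C@@H]1[C@@H](OC(=O)[C@@H](OC)c5ccccc5)CCc2cc(OC)ccc12)[C@@H]1[C@@H](OC(=O)[C@@H](OC)c5ccccc5)CCc2cc(OC)ccc12
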